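The route rests on a hidden symmetry of the butyrolactone ring. Without its C3 benzyl group, C4 is flanked by two CH2 groups (C3 and C5), so C2–C3–C4–C5 maps onto a mirror-symmetric 3-(arylmethyl)cyclobutanone made from eugenol and dichloroketene. A catalytic enantioselective Baeyer–Villiger oxidation then shifts one enantiotopic CH2 from carbon to oxygen: this single event forms the C5–O1 bond, closes the γ-lactone and fixes C4 as R. The ring B/ring C arm, built by an Evans syn aldol, is attached as a benzylic bromide trans to the C4 substituent, and one fluoride treatment frees all five hydroxyl groups.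

Key step: step 4

Remark: lactone atoms are numbered O1, C2 (carbonyl), C3, C4, C5; ring A is the guaiacyl ring on the C4 benzyl group, ring B the one on the C3 benzyl group, ring C the one of the diol arm. The antipode of the chiral ligand in step 4 is assumed to be chosen in a first trial so that the R lactone results.

Step 1
Reactants: 1 eugenol (4-allyl-2-methoxyphenol)
Product: 2 (4-allyl-2-methoxyphenoxy)triisopropylsilane
Conditions: TIPSCl, imidazole, DMF, rt
Reagents that add atoms: triisopropylsilyl chloride, CC(C)[Si](Cl)(C(C)C)C(C)C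
Why: Imidazole-promoted O-silylation of the phenol should give an aryl silyl ether that survives the ketene, zinc, peracid and enolate steps and is removed by fluoride at the end.

Step 2
Reactants: 2 (4-allyl-2-methoxyphenoxy)triisopropylsilane; 3 trichloroacetyl chloride
Product: 5 2,2-dichloro-3-[3-methoxy-4-(triisopropylsilyloxy)benzyl]cyclobutan-1-one (racemic), via dichloroketene 4 (not isolated)
Conditions: Zn–Cu couple, POCl3, Et2O, 35 °C
Reagents that add atoms: none
Why: Zinc dechlorinates 3 to dichloroketene, which should undergo the thermal [2+2] ketene–alkene cycloaddition with the terminal alkene, the carbonyl carbon bonding to the terminal CH2 so that the benzyl group sits at C3.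

Step 3
Reactants: 5 2,2-dichloro-3-[3-methoxy-4-(triisopropylsilyloxy)benzyl]cyclobutan-1-one
Product: 6 3-[3-methoxy-4-(triisopropylsilyloxy)benzyl]cyclobutan-1-one
Conditions: Zn dust, AcOH, rt to 50 °C
Reagents that add atoms: none
Why: Reductive dehalogenation of the α,α-dichloroketone (zinc enolate, protonation by AcOH) should remove both chlorines and leave the prochiral, mirror-symmetric cyclobutanone.

Step 4
Reactants: 6 3-[3-methoxy-4-(triisopropylsilyloxy)benzyl]cyclobutan-1-one
Product: 8 (R)-4-[3-methoxy-4-(triisopropylsilyloxy)benzyl]dihydrofuran-2(3H)-one, via Criegee adduct 7 (not isolated)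
Conditions: mCPBA (1.2 equiv), Sc(OTf)3 (5 mol %), C2-symmetric chiral N,N′-dioxide bis(amide) ligand (pipecolic acid-derived, 2,6-diisopropylanilide arms, 6 mol %), EtOAc, −20 °C
Reagents that add atoms: 3-chloroperoxybenzoic acid (mCPBA), OOC(=O)c1cccc(Cl)c1
Why: The Sc(OTf)3-activated ketone should add the peracid to give Criegee adduct 7, and the ring CH2 that lies antiperiplanar to the O–O bond then shifts from carbon to oxygen with loss of 3-chlorobenzoate, so that the C5–O1 bond forms as the C–C bond of the four-membered ring breaks. The closest known reaction type is the catalytic enantioselective Baeyer–Villiger desymmetrisation of prochiral 3-substituted cyclobutanones. The γ-lactone closes by a 1,2-shift ring expansion (four- to five-membered), driven by release of cyclobutanone strain, not by an end-to-end cyclisation. C4 becomes the only new stereocentre, and its R configuration is set by the chiral N,N′-dioxide–scandium complex, which should hold adduct 7 so that only one of the two enantiotopic CH2 groups can align with the O–O bond. The step needs enantiotopic-group selectivity (from the ligand) and chemoselectivity over the electron-rich silyloxyarene (from the high rate of strained-ketone oxidation at −20 °C); regioselectivity is not an issue because both candidate migrating groups are CH2 groups related by the mirror plane of 6.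

Step 5
Reactants: 9 methyl 3-bromo-4-hydroxy-5-methoxybenzoate (methyl 5-bromovanillate)
Product: 10 methyl 3-bromo-5-methoxy-4-(triisopropylsilyloxy)benzoate
Conditions: TIPSOTf, 2,6-lutidine, CH2Cl2, 0 °C to rt
Reagents that add atoms: triisopropylsilyl triflate, CC(C)[Si](OS(=O)(=O)C(F)(F)F)(C(C)C)C(C)C
Why: O-Silylation with the reactive silyl triflate should protect the hindered, acidic phenol of ring B as a robust silyl ether.

Step 6
Reactants: 10 methyl 3-bromo-5-methoxy-4-(triisopropylsilyloxy)benzoate; 11 (2-tert-butoxy-2-oxoethyl)zinc bromide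
Product: 12 methyl 3-(2-tert-butoxy-2-oxoethyl)-5-methoxy-4-(triisopropylsilyloxy)benzoate
Conditions: Pd(dba)2 (3 mol %), P(t-Bu)3 (3 mol %), THF, rt to 50 °C
Reagents that add atoms: none
Why: Palladium-catalysed α-arylation of the zinc ester enolate (Reformatsky–Negishi coupling: oxidative addition of the aryl bromide to zerovalent palladium, transmetalation, reductive elimination) should install the acetic ester arm under neutral conditions that spare the methyl ester and silyl ether.

Step 7
Reactants: 12 methyl 3-(2-tert-butoxy-2-oxoethyl)-5-methoxy-4-(triisopropylsilyloxy)benzoate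
Product: 13 2-[3-methoxy-5-(methoxycarbonyl)-2-(triisopropylsilyloxy)phenyl]acetic acid
Conditions: TFA, CH2Cl2, 0 °C to rt
Reagents that add atoms: none
Why: Acidolysis of the tert-butyl ester (loss of isobutene via the tert-butyl cation) should free the arylacetic acid while the methyl benzoate and the aryl silyl ether stay intact.

Step 8
Reactants: 13 2-[3-methoxy-5-(methoxycarbonyl)-2-(triisopropylsilyloxy)phenyl]acetic acid; 14 (S)-4-benzyloxazolidin-2-one
Product: 16 methyl 3-{2-[(S)-4-benzyl-2-oxooxazolidin-3-yl]-2-oxoethyl}-5-methoxy-4-(triisopropylsilyloxy)benzoate, via mixed pivalic anhydride 15 (not isolated)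
Conditions: PivCl, Et3N, THF, −20 °C; then 14, LiCl, −20 °C to rt
Reagents that add atoms: none
Why: N-Acylation of the oxazolidinone through the mixed pivalic anhydride (LiCl/Et3N activation) should occur at the less hindered arylacetyl carbonyl and give the imide needed for the auxiliary-controlled aldol.

Step 9
Reactants: 16 methyl 3-{2-[(S)-4-benzyl-2-oxooxazolidin-3-yl]-2-oxoethyl}-5-methoxy-4-(triisopropylsilyloxy)benzoate; 17 4-(tert-butyldimethylsilyloxy)-3-methoxybenzaldehyde
Product: 20 methyl 3-{(2S,3S)-1-[(S)-4-benzyl-2-oxooxazolidin-3-yl]-3-[4-(tert-butyldimethylsilyloxy)-3-methoxyphenyl]-3-hydroxy-1-oxopropan-2-yl}-5-methoxy-4-(triisopropylsilyloxy)benzoate, via dibutylboron enolate 18 (not isolated), via dibutylboron aldolate 19 (not isolated)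
Conditions: Bu2BOTf, i-Pr2NEt, CH2Cl2, 0 °C; then 17, −78 to 0 °C; then pH 7 buffer, MeOH, 30% H2O2, 0 °C
Reagents that add atoms: none
Why: In this Evans syn aldol the (Z)-boron enolate should react through a chair-like Zimmerman–Traxler transition state with the auxiliary carbonyl turned away (dipole minimised), so the aldehyde adds to the enolate face remote from the benzyl group and both new centres (2S,3S, ring B and hydroxyl syn) are set by the (S)-auxiliary.

Step 10
Reactants: 20 methyl 3-{(2S,3S)-1-[(S)-4-benzyl-2-oxooxazolidin-3-yl]-3-[4-(tert-butyldimethylsilyloxy)-3-methoxyphenyl]-3-hydroxy-1-oxopropan-2-yl}-5-methoxy-4-(triisopropylsilyloxy)benzoate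
Product: 21 methyl 3-{(1S,2R)-1-[4-(tert-butyldimethylsilyloxy)-3-methoxyphenyl]-1,3-dihydroxypropan-2-yl}-5-methoxy-4-(triisopropylsilyloxy)benzoate
Conditions: LiBH4, MeOH (1 equiv), THF, 0 °C
Reagents that add atoms: none
Why: Reductive cleavage of the auxiliary by hydride attack on the activated exocyclic imide carbonyl should give the primary alcohol, while the electron-rich aryl methyl ester is not reduced at 0 °C and both stereocentres are untouched (the descriptor of the ring B-bearing carbon changes to R by priority only).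

Step 11
Reactants: 21 methyl 3-{(1S,2R)-1-[4-(tert-butyldimethylsilyloxy)-3-methoxyphenyl]-1,3-dihydroxypropan-2-yl}-5-methoxy-4-(triisopropylsilyloxy)benzoate
Product: 22 methyl 3-{(1S,2R)-1,3-bis(tert-butyldimethylsilyloxy)-1-[4-(tert-butyldimethylsilyloxy)-3-methoxyphenyl]propan-2-yl}-5-methoxy-4-(triisopropylsilyloxy)benzoate
Conditions: TBSOTf, 2,6-lutidine, CH2Cl2, −78 to 0 °C
Reagents that add atoms: tert-butyldimethylsilyl triflate, CC(C)(C)[Si](C)(C)OS(=O)(=O)C(F)(F)F
Why: Bis-O-silylation under non-acidic conditions should mask the primary and the ionisation-prone benzylic hydroxyl groups for the hydride, bromination and enolate steps.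

Step 12
Reactants: 22 methyl 3-{(1S,2R)-1,3-bis(tert-butyldimethylsilyloxy)-1-[4-(tert-butyldimethylsilyloxy)-3-methoxyphenyl]propan-2-yl}-5-methoxy-4-(triisopropylsilyloxy)benzoate
Product: 23 {3-[(1S,2R)-1,3-bis(tert-butyldimethylsilyloxy)-1-[4-(tert-butyldimethylsilyloxy)-3-methoxyphenyl]propan-2-yl]-5-methoxy-4-(triisopropylsilyloxy)phenyl}methanol
Conditions: i-Bu2AlH, CH2Cl2, −78 to −40 °C; aqueous potassium sodium tartrate work-up
Reagents that add atoms: none
Why: Hydride reduction of the methyl ester by the aluminium hydride should give the benzylic alcohol of ring B without touching the silyl ethers.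

Step 13
Reactants: 23 {3-[(1S,2R)-1,3-bis(tert-butyldimethylsilyloxy)-1-[4-(tert-butyldimethylsilyloxy)-3-methoxyphenyl]propan-2-yl]-5-methoxy-4-(triisopropylsilyloxy)phenyl}methanol
Product: 24 {2-[(1S,2R)-1,3-bis(tert-butyldimethylsilyloxy)-1-[4-(tert-butyldimethylsilyloxy)-3-methoxyphenyl]propan-2-yl]-4-(bromomethyl)-6-methoxyphenoxy}triisopropylsilane
Conditions: CBr4, PPh3, CH2Cl2, 0 °C
Reagents that add atoms: carbon tetrabromide, BrC(Br)(Br)Br
Why: The Appel reaction (alkoxyphosphonium formation, SN2 displacement by bromide) should convert the primary benzylic alcohol to the bromide under neutral conditions that the silyl ethers tolerate.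

Step 14
Reactants: 8 (R)-4-[3-methoxy-4-(triisopropylsilyloxy)benzyl]dihydrofuran-2(3H)-one; 24 {2-[(1S,2R)-1,3-bis(tert-butyldimethylsilyloxy)-1-[4-(tert-butyldimethylsilyloxy)-3-methoxyphenyl]propan-2-yl]-4-(bromomethyl)-6-methoxyphenoxy}triisopropylsilane
Product: 26 (3R,4R)-3-{3-[(1S,2R)-1,3-bis(tert-butyldimethylsilyloxy)-1-[4-(tert-butyldimethylsilyloxy)-3-methoxyphenyl]propan-2-yl]-5-methoxy-4-(triisopropylsilyloxy)benzyl}-4-[3-methoxy-4-(triisopropylsilyloxy)benzyl]dihydrofuran-2(3H)-one, via lithium enolate 25 (not isolated)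
Conditions: LiN(SiMe3)2, THF, −78 °C; then 24, DMPU, −78 to −30 °C
Reagents that add atoms: none
Why: SN2 alkylation of the lactone lithium enolate by the benzylic bromide should occur on the face anti to the C4 benzyl group, setting C3 as R (3,4-trans, also the thermodynamically preferred arrangement).

Step 15
Reactants: 26 (3R,4R)-3-{3-[(1S,2R)-1,3-bis(tert-butyldimethylsilyloxy)-1-[4-(tert-butyldimethylsilyloxy)-3-methoxyphenyl]propan-2-yl]-5-methoxy-4-(triisopropylsilyloxy)benzyl}-4-[3-methoxy-4-(triisopropylsilyloxy)benzyl]dihydrofuran-2(3H)-one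
Product: 27 (3R,4R)-3-{3-[(1S,2R)-1,3-dihydroxy-1-(4-hydroxy-3-methoxyphenyl)propan-2-yl]-4-hydroxy-5-methoxybenzyl}-4-(4-hydroxy-3-methoxybenzyl)dihydrofuran-2(3H)-one (target)
Conditions: TBAF, AcOH, THF, 0 °C to rt
Reagents that add atoms: none
Why: Fluoride-mediated global desilylation should cleave the three aryl and two alkyl silyl ethers, the AcOH buffer keeping the phenols protonated so that quinone methide formation at the benzylic carbinol and epimerisation at C3 are avoided.

Compound list
1 | eugenol (4-allyl-2-methoxyphenol) | C=CCc1ccc(O)c(OC)c1 | starting material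
2 | (4-allyl-2-methoxyphenoxy)triisopropylsilane | C=CCc1ccc(O[Si](C(C)C)(C(C)C)C(C)C)c(OC)c1 | intermediate
3 | trichloroacetyl chloride | ClC(Cl)(Cl)C(Cl)=O | starting material
4 | dichloroketene | ClC(Cl)=C=O | intermediate
5 | 2,2-dichloro-3-[3-methoxy-4-(triisopropylsilyloxy)benzyl]cyclobutan-1-one (racemic) | O=C1CC(Cc2ccc(O[Si](C(C)C)(C(C)C)C(C)C)c(OC)c2)C1(Cl)Cl | intermediate
6 | 3-[3-methoxy-4-(triisopropylsilyloxy)benzyl]cyclobutan-1-one | O=C1CC(Cc2ccc(O[Si](C(C)C)(C(C)C)C(C)C)c(OC)c2)C1 | intermediate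
7 | Criegee adduct, 1-hydroxy-3-[3-methoxy-4-(triisopropylsilyloxy)benzyl]cyclobutyl 3-chlorobenzenecarboperoxoate | OC1(OOC(=O)c2cccc(Cl)c2)CC(Cc2ccc(O[Si](C(C)C)(C(C)C)C(C)C)c(OC)c2)C1 | intermediate
8 | (R)-4-[3-methoxy-4-(triisopropylsilyloxy)benzyl]dihydrofuran-2(3H)-one | COc1cc(C[C@H]2COC(=O)C2)ccc1O[Si](C(C)C)(C(C)C)C(C)C | intermediate
9 | methyl 3-bromo-4-hydroxy-5-methoxybenzoate | COC(=O)c1cc(Br)c(O)c(OC)c1 | starting material
10 | methyl 3-bromo-5-methoxy-4-(triisopropylsilyloxy)benzoate | COC(=O)c1cc(Br)c(O[Si](C(C)C)(C(C)C)C(C)C)c(OC)c1 | intermediate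
11 | (2-tert-butoxy-2-oxoethyl)zinc bromide | CC(C)(C)OC(=O)C[Zn]Br | starting material
12 | methyl 3-(2-tert-butoxy-2-oxoethyl)-5-methoxy-4-(triisopropylsilyloxy)benzoate | COC(=O)c1cc(CC(=O)OC(C)(C)C)c(O[Si](C(C)C)(C(C)C)C(C)C)c(OC)c1 | intermediate
13 | 2-[3-methoxy-5-(methoxycarbonyl)-2-(triisopropylsilyloxy)phenyl]acetic acid | COC(=O)c1cc(CC(=O)O)c(O[Si](C(C)C)(C(C)C)C(C)C)c(OC)c1 | intermediate
14 | (S)-4-benzyloxazolidin-2-one | O=C1N[C@@H](Cc2ccccc2)CO1 | starting material
15 | 2-[3-methoxy-5-(methoxycarbonyl)-2-(triisopropylsilyloxy)phenyl]acetic pivalic anhydride | COC(=O)c1cc(CC(=O)OC(=O)C(C)(C)C)c(O[Si](C(C)C)(C(C)C)C(C)C)c(OC)c1 | intermediate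
16 | methyl 3-{2-[(S)-4-benzyl-2-oxooxazolidin-3-yl]-2-oxoethyl}-5-methoxy-4-(triisopropylsilyloxy)benzoate | COC(=O)c1cc(CC(=O)N2[C@@H](Cc3ccccc3)COC2=O)c(O[Si](C(C)C)(C(C)C)C(C)C)c(OC)c1 | intermediate
17 | 4-(tert-butyldimethylsilyloxy)-3-methoxybenzaldehyde | COc1cc(C=O)ccc1O[Si](C)(C)C(C)(C)C | starting material
18 | dibutylboron (Z)-enolate of 16 | CCCCB(CCCC)O/C(=C\c1cc(C(=O)OC)cc(OC)c1O[Si](C(C)C)(C(C)C)C(C)C)N1[C@@H](Cc2ccccc2)COC1=O | intermediate
19 | dibutylboron aldolate of 20 | COC(=O)c1cc(OC)c(O[Si](C(C)C)(C(C)C)C(C)C)c(c1)[C@H](C(=O)N1[C@@H](Cc2ccccc2)COC1=O)[C@H](OB(CCCC)CCCC)c1ccc(O[Si](C)(C)C(C)(C)C)c(OC)c1 | intermediate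
20 | methyl 3-{(2S,3S)-1-[(S)-4-benzyl-2-oxooxazolidin-3-yl]-3-[4-(tert-butyldimethylsilyloxy)-3-methoxyphenyl]-3-hydroxy-1-oxopropan-2-yl}-5-methoxy-4-(triisopropylsilyloxy)benzoate | COC(=O)c1cc(OC)c(O[Si](C(C)C)(C(C)C)C(C)C)c(c1)[C@H](C(=O)N1[C@@H](Cc2ccccc2)COC1=O)[C@H](O)c1ccc(O[Si](C)(C)C(C)(C)C)c(OC)c1 | intermediate
21 | methyl 3-{(1S,2R)-1-[4-(tert-butyldimethylsilyloxy)-3-methoxyphenyl]-1,3-dihydroxypropan-2-yl}-5-methoxy-4-(triisopropylsilyloxy)benzoate | COC(=O)c1cc(OC)c(O[Si](C(C)C)(C(C)C)C(C)C)c(c1)[C@H](CO)[C@H](O)c1ccc(O[Si](C)(C)C(C)(C)C)c(OC)c1 | intermediate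
22 | methyl 3-{(1S,2R)-1,3-bis(tert-butyldimethylsilyloxy)-1-[4-(tert-butyldimethylsilyloxy)-3-methoxyphenyl]propan-2-yl}-5-methoxy-4-(triisopropylsilyloxy)benzoate | COC(=O)c1cc(OC)c(O[Si](C(C)C)(C(C)C)C(C)C)c(c1)[C@H](CO[Si](C)(C)C(C)(C)C)[C@H](O[Si](C)(C)C(C)(C)C)c1ccc(O[Si](C)(C)C(C)(C)C)c(OC)c1 | intermediate
23 | {3-[(1S,2R)-1,3-bis(tert-butyldimethylsilyloxy)-1-[4-(tert-butyldimethylsilyloxy)-3-methoxyphenyl]propan-2-yl]-5-methoxy-4-(triisopropylsilyloxy)phenyl}methanol | OCc1cc(OC)c(O[Si](C(C)C)(C(C)C)C(C)C)c(c1)[C@H](CO[Si](C)(C)C(C)(C)C)[C@H](O[Si](C)(C)C(C)(C)C)c1ccc(O[Si](C)(C)C(C)(C)C)c(OC)c1 | intermediate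
24 | {2-[(1S,2R)-1,3-bis(tert-butyldimethylsilyloxy)-1-[4-(tert-butyldimethylsilyloxy)-3-methoxyphenyl]propan-2-yl]-4-(bromomethyl)-6-methoxyphenoxy}triisopropylsilane | BrCc1cc(OC)c(O[Si](C(C)C)(C(C)C)C(C)C)c(c1)[C@H](CO[Si](C)(C)C(C)(C)C)[C@H](O[Si](C)(C)C(C)(C)C)c1ccc(O[Si](C)(C)C(C)(C)C)c(OC)c1 | intermediate
25 | lithium enolate of 8, lithium (R)-4-[3-methoxy-4-(triisopropylsilyloxy)benzyl]-4,5-dihydrofuran-2-olate | COc1cc(C[C@H]2COC(O[Li])=C2)ccc1O[Si](C(C)C)(C(C)C)C(C)C | intermediate
26 | (3R,4R)-3-{3-[(1S,2R)-1,3-bis(tert-butyldimethylsilyloxy)-1-[4-(tert-butyldimethylsilyloxy)-3-methoxyphenyl]propan-2-yl]-5-methoxy-4-(triisopropylsilyloxy)benzyl}-4-[3-methoxy-4-(triisopropylsilyloxy)benzyl]dihydrofuran-2(3H)-one | COc1cc(C[C@H]2COC(=O)[C@@H]2Cc2cc(OC)c(O[Si](C(C)C)(C(C)C)C(C)C)c([C@H](CO[Si](C)(C)C(C)(C)C)[C@H](O[Si](C)(C)C(C)(C)C)c3ccc(O[Si](C)(C)C(C)(C)C)c(OC)c3)c2)ccc1O[Si](C(C)C)(C(C)C)C(C)C | intermediate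
27 | (3R,4R)-3-{3-[(1S,2R)-1,3-dihydroxy-1-(4-hydroxy-3-methoxyphenyl)propan-2-yl]-4-hydroxy-5-methoxybenzyl}-4-(4-hydroxy-3-methoxybenzyl)dihydrofuran-2(3H)-one | COc1cc(C[C@H]2COC(=O)[C@@H]2Cc2cc(OC)c(O)c([C@H](CO)[C@H](O)c3ccc(O)c(OC)c3)c2)ccc1O | target

Total step count: 15.
Longest linear sequence: 11 steps (steps 5 to 15, from compound 9); the eugenol branch contributes steps 1 to 4 and joins at step 14.

Steps most likely to fail

Step 4. The catalyst may discriminate poorly between the two enantiotopic ring methylenes, because the only differentiating group (the arylmethyl arm at C3 of the cyclobutanone) is remote and flexible, and an uncatalysed background oxidation would erode the enantiomeric purity further. Fallback, from 6 back to 8: stereocontrol would be moved from the catalyst to a covalently bound auxiliary. Ketone 6 would be ketalised with enantiopure anti-pentane-2,4-diol (pyridinium p-toluenesulfonate, benzene, reflux with removal of water) to give the chiral spiroketal 2-[3-methoxy-4-(triisopropylsilyloxy)benzyl]-trans-6,8-dimethyl-5,9-dioxaspiro[3.5]nonane F1, in which the two ring CH2 groups are diastereotopic. Lewis acid-promoted peracid oxidation of F1 (mCPBA, SnCl4, CH2Cl2, −100 °C, then aqueous work-up) should open the ketal to a tethered oxocarbenium ion, add the peracid and shift one CH2 group selectively to oxygen, releasing the diol and giving lactone 8 by the same C5–O1 bond formation. The diol antipode would be chosen to give the R lactone.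

Step 9. Reversible aldolisation of the boron aldolate, which is an electron-rich benzylic alkoxide next to an aryl-stabilised enolate carbon, may erode the configuration of the carbinol centre, and addition to the deactivated aldehyde may be slow. Fallback, from crude 20 back to pure 20: the carbinol centre would be set by reduction instead of by the aldol transition state. The mixture of 20 and its carbinol epimer, the anti adduct methyl 3-{(2S,3R)-1-[(S)-4-benzyl-2-oxooxazolidin-3-yl]-3-[4-(tert-butyldimethylsilyloxy)-3-methoxyphenyl]-3-hydroxy-1-oxopropan-2-yl}-5-methoxy-4-(triisopropylsilyloxy)benzoate F2, would be oxidised with Dess–Martin periodinane (NaHCO3, CH2Cl2, 0 °C) to the single β-keto imide methyl 3-{(2S)-1-[(S)-4-benzyl-2-oxooxazolidin-3-yl]-3-[4-(tert-butyldimethylsilyloxy)-3-methoxyphenyl]-1,3-dioxopropan-2-yl}-5-methoxy-4-(triisopropylsilyloxy)benzoate F3, whose C2 centre is shielded from enolisation by allylic strain in the imide. Chelation-controlled reduction of F3 with Zn(BH4)2 (CH2Cl2/Et2O, −20 °C) should then return the syn adduct 20.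

Step 10. Hydride may attack the endocyclic carbamate carbonyl instead of the hindered α-aryl acyl group (ring opening of the auxiliary), the lithium aldolate may fragment by retro-aldol reaction, and the aryl ester may be partly reduced. Fallback, from 20 back to 21: cleavage and reduction would be separated. Hydrolysis of 20 with LiOH/H2O2 (THF/H2O, 0 °C), which is selective for the exocyclic carbonyl, should give (2S,3S)-3-[4-(tert-butyldimethylsilyloxy)-3-methoxyphenyl]-3-hydroxy-2-[3-methoxy-5-(methoxycarbonyl)-2-(triisopropylsilyloxy)phenyl]propanoic acid F4 together with recovered 14. Chemoselective reduction of the carboxylic acid of F4 with BH3·SMe2 (THF, 0 °C to rt), which leaves the methyl benzoate untouched, should then give diol 21.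

Further compounds
F1 | step 4 | 2-[3-methoxy-4-(triisopropylsilyloxy)benzyl]-trans-6,8-dimethyl-5,9-dioxaspiro[3.5]nonane (one enantiomer; diol-derived stereocentres left unspecified in the SMILES) | CC1CC(C)OC2(CC(Cc3ccc(O[Si](C(C)C)(C(C)C)C(C)C)c(OC)c3)C2)O1
F2 | step 9 | methyl 3-{(2S,3R)-1-[(S)-4-benzyl-2-oxooxazolidin-3-yl]-3-[4-(tert-butyldimethylsilyloxy)-3-methoxyphenyl]-3-hydroxy-1-oxopropan-2-yl}-5-methoxy-4-(triisopropylsilyloxy)benzoate | COC(=O)c1cc(OC)c(O[Si](C(C)C)(C(C)C)C(C)C)c(c1)[C@H](C(=O)N1[C@@H](Cc2ccccc2)COC1=O)[C@@H](O)c1ccc(O[Si](C)(C)C(C)(C)C)c(OC)c1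
F3 | step 9 | methyl 3-{(2S)-1-[(S)-4-benzyl-2-oxooxazolidin-3-yl]-3-[4-(tert-butyldimethylsilyloxy)-3-methoxyphenyl]-1,3-dioxopropan-2-yl}-5-methoxy-4-(triisopropylsilyloxy)benzoate | COC(=O)c1cc(OC)c(O[Si](C(C)C)(C(C)C)C(C)C)c(c1)[C@H](C(=O)N1[C@@H](Cc2ccccc2)COC1=O)C(=O)c1ccc(O[Si](C)(C)C(C)(C)C)c(OC)c1
F4 | step 10 | (2S,3S)-3-[4-(tert-butyldimethylsilyloxy)-3-methoxyphenyl]-3-hydroxy-2-[3-methoxy-5-(methoxycarbonyl)-2-(triisopropylsilyloxy)phenyl]propanoic acid | COC(=O)c1cc(OC)c(O[Si](C(C)C)(C(C)C)C(C)C)c(c1)[C@H](C(=O)O)[C@H](O)c1ccc(O[Si](C)(C)C(C)(C)C)c(OC)c1
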